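The flavanone ring C (O1–C2–C3–C4) is cut into a salicylaldehyde, which carries ring A, O1 and C4, and an internal alkyne, whose two carbons become C2 and C3 and already bear the 4-benzyloxyphenyl group and the complete apigenin unit. One rhodium-catalysed operation, aldehyde C–H addition across the alkyne followed by oxa-Michael closure, forms C3–C4 and O1–C2 and sets the trans relationship. Regiocontrol should come from the flavone C4 carbonyl, which can chelate rhodium at the carbon that becomes C3, and from the electron-rich aryl group on the carbon that becomes C2. The racemate is resolved, then all six benzyl ethers are removed.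

Key step: step 5

Step 1
Reactants: 1 apigenin
Product: 2 tri-O-benzylapigenin (5,7-bis(benzyloxy)-2-[4-(benzyloxy)phenyl]-4H-chromen-4-one)
Conditions: BnBr (4 equiv), K2CO3 (5 equiv), DMF, 80 °C
Reagents that add atoms: benzyl bromide, BrCc1ccccc1
Why: Williamson ether synthesis: all three phenoxides of 1 are alkylated, the hydrogen-bonded 5-OH last, which excess reagent and heating should overcome.

Step 2
Reactants: 2 tri-O-benzylapigenin
Product: 4 3-iodo-tri-O-benzylapigenin (5,7-bis(benzyloxy)-2-[4-(benzyloxy)phenyl]-3-iodo-4H-chromen-4-one), via 3-lithioflavone 3 (not isolated)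
Conditions: LDA (commercial solution, 1.3 equiv), THF, −78 °C; then I2, −78 °C to rt
Reagents that add atoms: iodine, II
Why: Lithiation–electrophilic trapping: LDA should remove the flavone C3–H (the only vinylic C–H of the pyrone, flanked by the carbonyl) and iodine quenches the vinyllithium, which avoids the ring-A iodination that electrophilic conditions would give.

Step 3
Reactants: 4 3-iodo-tri-O-benzylapigenin; 5 1-(benzyloxy)-4-ethynylbenzene
Product: 6 3-alkynylflavone (5,7-bis(benzyloxy)-2-[4-(benzyloxy)phenyl]-3-{[4-(benzyloxy)phenyl]ethynyl}-4H-chromen-4-one)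
Conditions: PdCl2(PPh3)2 (5 mol %), CuI (10 mol %), Et3N, DMF, 60 °C
Reagents that add atoms: none
Why: Sonogashira coupling: the 3-iodochromone should behave as an electron-poor vinyl iodide in oxidative addition and couple with the copper acetylide of 5, while the tertiary amine leaves the pyrone ring intact.

Step 4
Reactants: 7 2,4,6-trihydroxybenzaldehyde
Product: 8 4,6-bis(benzyloxy)-2-hydroxybenzaldehyde
Conditions: BnBr (2.1 equiv), K2CO3, DMF, 0 °C to rt
Reagents that add atoms: benzyl bromide, BrCc1ccccc1
Why: Regioselective Williamson etherification: the 4-OH and one ortho OH are alkylated, while the remaining ortho OH is held in a hydrogen bond to the formyl group and should stay free with two equivalents of benzyl bromide.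

Step 5
Reactants: 6 3-alkynylflavone; 8 4,6-bis(benzyloxy)-2-hydroxybenzaldehyde
Product: 10 racemic trans-hexa-O-benzyl flavanone–flavone, via E-enone 9 (not isolated)
Conditions: [RhCl(cod)]2 (5 mol %), 1,1'-bis(diphenylphosphino)ferrocene (dppf, 10 mol %), CsF (1 equiv), toluene, 100 °C
Reagents that add atoms: none
Why: The phenoxide-bound aldehyde C–H bond of 8 adds oxidatively to monovalent rhodium to give a five-membered acyl rhodium hydride chelate, alkyne 6 inserts into Rh–H with syn delivery of hydride to the carbon bearing the 4-benzyloxyphenyl group, and C–C reductive elimination joins the acyl carbon (C4) to the carbon bearing the flavone (C3) to give E-enone 9; the caesium phenoxide of 9 then adds through O1 to the benzylidene carbon (C2) and the enolate is protonated at C3. The closest known reaction type is the tandem rhodium-catalysed hydroacylation of internal alkynes with salicylaldehydes and oxa-Michael addition that gives trans-2,3-disubstituted chroman-4-ones, here applied to an unsymmetrical diaryl-type alkyne. Ring C closes in the 6-endo-trig mode, as in the chalcone-to-flavanone cyclisation. C2 is created in the oxa-Michael step without control of absolute configuration, so 10 is racemic, and C3 is set by enolate protonation and should equilibrate under fluoride to the diequatorial 2,3-trans arrangement (thermodynamic control). The step needs regioselective hydrometalation, which two features of 6 should secure: the flavone C4 carbonyl can hold rhodium in a five-membered chelate on the alkyne carbon next to flavone C3, and the electron-releasing 4-benzyloxyphenyl group makes its own alkyne carbon the better hydride acceptor. Chemoselectivity should follow from the inertness of the fully substituted pyrone ring of the flavone toward phenoxide and rhodium hydride.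

Step 6
Reactants: 10 racemic trans-hexa-O-benzyl flavanone–flavone
Product: 11 (2S,3R)-hexa-O-benzyl flavanone–flavone
Conditions: preparative SFC, amylose tris(3,5-dimethylphenylcarbamate) stationary phase, CO2/i-PrOH/CH2Cl2
Reagents that add atoms: none
Why: Chromatographic resolution on a chiral stationary phase should supply the (2S,3R) antipode, to be assigned by electronic circular dichroism of the flavanone chromophore; the unwanted antipode could be racemised by fluoride-mediated ring opening and reclosure and recycled.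

Step 7
Reactants: 11 (2S,3R)-hexa-O-benzyl flavanone–flavone
Product: 12 target, (2S,3R)-3-[5,7-dihydroxy-2-(4-hydroxyphenyl)-4-oxo-4H-chromen-3-yl]-5,7-dihydroxy-2-(4-hydroxyphenyl)chroman-4-one
Conditions: H2 (1 atm), Pd/C (10 %), THF/MeOH, rt
Reagents that add atoms: none
Why: Heterogeneous hydrogenolysis of the six benzyl ethers under neutral conditions should leave the flavone double bond, both carbonyl groups and the base-labile C2 and C3 stereocentres untouched.

Compound list

1 | apigenin | O=c1cc(-c2ccc(O)cc2)oc2cc(O)cc(O)c12 | starting material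
2 | tri-O-benzylapigenin, 5,7-bis(benzyloxy)-2-[4-(benzyloxy)phenyl]-4H-chromen-4-one | O=c1cc(-c2ccc(OCc3ccccc3)cc2)oc2cc(OCc3ccccc3)cc(OCc3ccccc3)c12 | intermediate
3 | 3-lithio-tri-O-benzylapigenin (not isolated) | O=c1c([Li])c(-c2ccc(OCc3ccccc3)cc2)oc2cc(OCc3ccccc3)cc(OCc3ccccc3)c12 | intermediate
4 | 5,7-bis(benzyloxy)-2-[4-(benzyloxy)phenyl]-3-iodo-4H-chromen-4-one | O=c1c(I)c(-c2ccc(OCc3ccccc3)cc2)oc2cc(OCc3ccccc3)cc(OCc3ccccc3)c12 | intermediate
5 | 1-(benzyloxy)-4-ethynylbenzene | C#Cc1ccc(OCc2ccccc2)cc1 | starting material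
6 | 5,7-bis(benzyloxy)-2-[4-(benzyloxy)phenyl]-3-{[4-(benzyloxy)phenyl]ethynyl}-4H-chromen-4-one | O=c1c(C#Cc2ccc(OCc3ccccc3)cc2)c(-c2ccc(OCc3ccccc3)cc2)oc2cc(OCc3ccccc3)cc(OCc3ccccc3)c12 | intermediate
7 | 2,4,6-trihydroxybenzaldehyde | O=Cc1c(O)cc(O)cc1O | starting material
8 | 4,6-bis(benzyloxy)-2-hydroxybenzaldehyde | O=Cc1c(O)cc(OCc2ccccc2)cc1OCc1ccccc1 | intermediate
9 | (E)-1-[2,4-bis(benzyloxy)-6-hydroxyphenyl]-3-[4-(benzyloxy)phenyl]-2-{5,7-bis(benzyloxy)-2-[4-(benzyloxy)phenyl]-4-oxo-4H-chromen-3-yl}prop-2-en-1-one (not isolated) | O=C(c1c(O)cc(OCc2ccccc2)cc1OCc1ccccc1)/C(=C/c1ccc(OCc2ccccc2)cc1)c1c(-c2ccc(OCc3ccccc3)cc2)oc2cc(OCc3ccccc3)cc(OCc3ccccc3)c2c1=O | intermediate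
10 | racemic trans-5,7-bis(benzyloxy)-2-[4-(benzyloxy)phenyl]-3-{5,7-bis(benzyloxy)-2-[4-(benzyloxy)phenyl]-4-oxo-4H-chromen-3-yl}chroman-4-one; racemate of (2S,3R) and (2R,3S), SMILES written as the pair of enantiomers | O=C1c2c(OCc3ccccc3)cc(OCc3ccccc3)cc2O[C@H](c2ccc(OCc3ccccc3)cc2)[C@H]1c1c(-c2ccc(OCc3ccccc3)cc2)oc2cc(OCc3ccccc3)cc(OCc3ccccc3)c2c1=O.O=C1c2c(OCc3ccccc3)cc(OCc3ccccc3)cc2O[C@@H](c2ccc(OCc3ccccc3)cc2)[C@@H]1c1c(-c2ccc(OCc3ccccc3)cc2)oc2cc(OCc3ccccc3)cc(OCc3ccccc3)c2c1=O | intermediate
11 | (2S,3R)-5,7-bis(benzyloxy)-2-[4-(benzyloxy)phenyl]-3-{5,7-bis(benzyloxy)-2-[4-(benzyloxy)phenyl]-4-oxo-4H-chromen-3-yl}chroman-4-one | O=C1c2c(OCc3ccccc3)cc(OCc3ccccc3)cc2O[C@H](c2ccc(OCc3ccccc3)cc2)[C@H]1c1c(-c2ccc(OCc3ccccc3)cc2)oc2cc(OCc3ccccc3)cc(OCc3ccccc3)c2c1=O | intermediate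
12 | (2S,3R)-3-[5,7-dihydroxy-2-(4-hydroxyphenyl)-4-oxo-4H-chromen-3-yl]-5,7-dihydroxy-2-(4-hydroxyphenyl)chroman-4-one (CNP0208264.1) | O=C1c2c(O)cc(O)cc2O[C@H](c2ccc(O)cc2)[C@H]1c1c(-c2ccc(O)cc2)oc2cc(O)cc(O)c2c1=O | target

Total step count: 7. Longest linear sequence: 6 steps (steps 1, 2, 3, 5, 6, 7 from apigenin).

Steps most likely to fail

1. Step 5. The hydride may be delivered to the wrong alkyne carbon, which after cyclisation would lead to the 2-flavonyl-3-aryl regioisomer, or decarbonylation of the hindered acyl rhodium hydride may outrun insertion into the bulky alkyne. The fallback sets out from 2 and 4 and comes back at 10; it forms the C3–flavone C3 bond directly instead of building ring C. Conjugate hydride reduction of flavone 2 (LiBH(s-Bu)3, THF, −78 °C) with trapping of the enolate by Me3SiCl should give racemic 5,7-bis(benzyloxy)-2-[4-(benzyloxy)phenyl]-4-(trimethylsilyloxy)-2H-chromene F1. Palladium-catalysed alpha-arylation of this silyl enol ether with iodide 4 (Pd(dba)2, P(t-Bu)3, ZnF2, CsF, DMF, 80 °C) should then give 10 after fluoride-mediated equilibration to the trans isomer.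

2. Step 2. Lithiation may be incomplete or unselective, through competing deprotonation of the benzylic ether positions or addition of the amide to C2 of the pyrone. The fallback sets out from 8 and 5 and comes back at 4; it builds the iodinated pyrone ring instead of iodinating it. Benzylation of 8 (BnBr, K2CO3, DMF) should give 2,4,6-tris(benzyloxy)benzaldehyde F2. Addition of the lithium acetylide of 5 (n-BuLi, THF, −78 °C) should give racemic 1-[2,4,6-tris(benzyloxy)phenyl]-3-[4-(benzyloxy)phenyl]prop-2-yn-1-ol F3, and oxidation (MnO2, CH2Cl2) the ynone 1-[2,4,6-tris(benzyloxy)phenyl]-3-[4-(benzyloxy)phenyl]prop-2-yn-1-one F4. Iodocyclisation with ICl (CH2Cl2, −78 °C), in which one ortho benzyloxy oxygen attacks the iodonium-activated alkyne and loses its benzyl group, should give 4.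

3. Step 7. Over-reduction may occur (hydrogenolysis of the benzylic C2–O1 bond or saturation of the flavone double bond), or removal of the two hindered peri benzyl ethers may stall. The fallback sets out from 11 and comes back at 12; it replaces reductive cleavage by Lewis-acid dealkylation with a cation scavenger (BCl3, pentamethylbenzene, CH2Cl2, −78 °C), which transfers the benzyl cations to the scavenger at low temperature without hydrogen or metal. It makes no new compound (F0).

Further compounds

F1 | step 5 | racemic 5,7-bis(benzyloxy)-2-[4-(benzyloxy)phenyl]-4-(trimethylsilyloxy)-2H-chromene | C[Si](C)(C)OC1=CC(c2ccc(OCc3ccccc3)cc2)Oc2cc(OCc3ccccc3)cc(OCc3ccccc3)c12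
F2 | step 2 | 2,4,6-tris(benzyloxy)benzaldehyde | O=Cc1c(OCc2ccccc2)cc(OCc2ccccc2)cc1OCc1ccccc1
F3 | step 2 | racemic 1-[2,4,6-tris(benzyloxy)phenyl]-3-[4-(benzyloxy)phenyl]prop-2-yn-1-ol | OC(C#Cc1ccc(OCc2ccccc2)cc1)c1c(OCc2ccccc2)cc(OCc2ccccc2)cc1OCc1ccccc1
F4 | step 2 | 1-[2,4,6-tris(benzyloxy)phenyl]-3-[4-(benzyloxy)phenyl]prop-2-yn-1-one | O=C(C#Cc1ccc(OCc2ccccc2)cc1)c1c(OCc2ccccc2)cc(OCc2ccccc2)cc1OCc1ccccc1
F0 | step 7 | none | none
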